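The route rests on opening ring A (the 5-hydroxyindole) at C3–C3a and N1–C7a. Its benzo ring, C3a and C4 to C7a, carries oxygen at C5 para to the nitrogen-bearing C7a, the pattern of 1,4-benzoquinone. In one operation the quinone is annulated by a secondary enamine: the β-carbon bonds to a quinone CH, the nitrogen condenses on the neighbouring carbonyl, the pyrrole ring closes and the far carbonyl emerges as the free C5 phenol. The enamine comes from the ring C arylacetaldehyde, already joined to N-tosyl-6-prenylindole B, and 3-aminopropanenitrile, whose 2-cyanoethyl group is later shed with base together with the tosyl group.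

Key step: step 9

Remark: 2-cyanoethyl is chosen for N1 of ring A over a benzyl-type group so that both nitrogen groups leave under alkoxide base and no dissolving metal meets the tetramethoxybenzene or the prenyl group; the step 8 product is a tautomeric aldimine/enamine pair, numbered 14/15 and used crude.

Step 1
Reactants: 1 6-bromo-1H-indole
Product: 2 6-(3-methylbut-2-en-1-yl)-1H-indole
Conditions: prenyl-B(pin) (1.5 equiv), PdCl2(IPent)(3-chloropyridine) (2 mol%), 5 M aq KOH, THF, 70 °C
Reagents that add atoms: 4,4,5,5-tetramethyl-2-(3-methylbut-2-en-1-yl)-1,3,2-dioxaborolane, CC(C)=CCB1OC(C)(C)C(C)(C)O1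
Why: Suzuki–Miyaura coupling of an allylic boronate, in which the very bulky carbene ligand IPent (1,3-bis[2,6-di(pentan-3-yl)phenyl]imidazol-2-ylidene) should direct reductive elimination to the unsubstituted allyl terminus and give the linear prenyl isomer, while the free indole N–H tolerates the aqueous base.

Step 2
Reactants: 2 6-(3-methylbut-2-en-1-yl)-1H-indole
Product: 4 3-iodo-6-(3-methylbut-2-en-1-yl)-1-tosyl-1H-indole, via 3-iodo-6-prenylindole 3 (not isolated)
Conditions: I2 (1.05 equiv), KOH, DMF, 0 °C → rt; extractive work-up; crude, NaH, TsCl, THF, 0 °C → rt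
Reagents that add atoms: iodine, [I][I]; 4-methylbenzenesulfonyl chloride, Cc1ccc(S(=O)(=O)Cl)cc1
Why: Electrophilic aromatic iodination of the indolide at C3 is far faster than attack on the trisubstituted alkene, and N-sulfonylation of the sodium indolide then stabilises the labile 3-iodoindole and deactivates indole B for the later quinone step.

Step 3
Reactants: 4 3-iodo-6-(3-methylbut-2-en-1-yl)-1-tosyl-1H-indole
Product: 6 6-(3-methylbut-2-en-1-yl)-3-(4,4,5,5-tetramethyl-1,3,2-dioxaborolan-2-yl)-1-tosyl-1H-indole, via indol-3-ylmagnesium chloride 5 (not isolated)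
Conditions: i-PrMgCl·LiCl (1.1 equiv), THF, −40 °C; then i-PrOB(pin), −40 °C → rt
Reagents that add atoms: 2-isopropoxy-4,4,5,5-tetramethyl-1,3,2-dioxaborolane, CC(C)OB1OC(C)(C)C(C)(C)O1
Why: Iodine–magnesium exchange is fast at low temperature, the 3-magnesiated N-sulfonylindole keeps its position there, and the Grignard reagent is borylated by the alkoxyboronate (electrophilic borylation), with the alkene and sulfonamide left alone.

Step 4
Reactants: 7 1,2,4,5-tetramethoxybenzene
Product: 8 1,4-dibromo-2,3,5,6-tetramethoxybenzene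
Conditions: Br2 (2.2 equiv), CH2Cl2, 0 °C → rt
Reagents that add atoms: bromine, BrBr
Why: Electrophilic aromatic bromination; the two free positions are the only ones available and each is activated by two ortho methoxy groups.

Step 5
Reactants: 8 1,4-dibromo-2,3,5,6-tetramethoxybenzene
Product: 10 2-(4-bromo-2,3,5,6-tetramethoxyphenyl)ethan-1-ol, via aryllithium 9 (not isolated)
Conditions: n-BuLi (1.05 equiv), THF, −78 °C; ethylene oxide (3 equiv), −78 → 0 °C; aq NH4Cl
Reagents that add atoms: oxirane, C1CO1
Why: Bromine–lithium exchange stops after one bromine because a second exchange would build a dianion, and the aryllithium opens the unhindered epoxide (SN2 ring opening), which desymmetrises ring C and installs the two carbons that become C3 and C2 of indole A.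

Step 6
Reactants: 10 2-(4-bromo-2,3,5,6-tetramethoxyphenyl)ethan-1-ol; 6 6-(3-methylbut-2-en-1-yl)-3-(4,4,5,5-tetramethyl-1,3,2-dioxaborolan-2-yl)-1-tosyl-1H-indole (1.3 equiv)
Product: 11 2-{2,3,5,6-tetramethoxy-4-[6-(3-methylbut-2-en-1-yl)-1-tosyl-1H-indol-3-yl]phenyl}ethan-1-ol
Conditions: Pd(OAc)2 (5 mol%), SPhos (10 mol%), K3PO4, toluene/H2O, 90 °C
Reagents that add atoms: none
Why: Suzuki–Miyaura biaryl coupling; the dialkylbiarylphosphine is chosen for the di-ortho-methoxy bromide, the N-tosyl group slows protodeboronation of the 3-indolylboronate, and the free primary alcohol is a spectator.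

Step 7
Reactants: 11 2-{2,3,5,6-tetramethoxy-4-[6-(3-methylbut-2-en-1-yl)-1-tosyl-1H-indol-3-yl]phenyl}ethan-1-ol
Product: 12 2-{2,3,5,6-tetramethoxy-4-[6-(3-methylbut-2-en-1-yl)-1-tosyl-1H-indol-3-yl]phenyl}acetaldehyde
Conditions: Dess–Martin periodinane (1.2 equiv), CH2Cl2, 0 °C → rt; used crude
Reagents that add atoms: none
Why: Dess–Martin oxidation of a primary alcohol stops at the aldehyde under neutral non-aqueous conditions and should leave the prenyl alkene, the sulfonamide and the aryl ethers untouched.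

Step 8
Reactants: 12 2-{2,3,5,6-tetramethoxy-4-[6-(3-methylbut-2-en-1-yl)-1-tosyl-1H-indol-3-yl]phenyl}acetaldehyde; 13 3-aminopropanenitrile (1.05 equiv)
Product: 15 (E)-3-[(2-{2,3,5,6-tetramethoxy-4-[6-(3-methylbut-2-en-1-yl)-1-tosyl-1H-indol-3-yl]phenyl}ethenyl)amino]propanenitrile, via aldimine tautomer 14 (not isolated)
Conditions: 4 Å MS, CH2Cl2, rt; filtered and used at once
Reagents that add atoms: none
Why: Condensation of an aldehyde with a primary amine (imine formation) followed by imine–enamine tautomerism; sieves remove the water and the crude tautomer pair, whose enamine form is the carbon nucleophile, is taken on directly.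

Step 9
Reactants: 15 (E)-3-[(2-{2,3,5,6-tetramethoxy-4-[6-(3-methylbut-2-en-1-yl)-1-tosyl-1H-indol-3-yl]phenyl}ethenyl)amino]propanenitrile; 16 1,4-benzoquinone (1.3 equiv)
Product: 19 3-(5-hydroxy-3-{2,3,5,6-tetramethoxy-4-[6-(3-methylbut-2-en-1-yl)-1-tosyl-1H-indol-3-yl]phenyl}-1H-indol-1-yl)propanenitrile, via hydroquinone adduct 17 (not isolated), via quinone 18 (not isolated)
Conditions: 15 added to 16, CH2Cl2, −20 °C → rt; then AcOH (2 equiv), rt
Reagents that add atoms: none
Why: Proposed new method: the enamine β-carbon (the carbon bearing ring C) adds to a CH of the quinone (Michael addition) and the adduct enolises to hydroquinone 17, which a second molecule of quinone oxidises to quinone 18; the enamine nitrogen then attacks the carbonyl carbon beside the new C–C bond, water is lost, and the hydroquinone produced in the oxidation reduces the resulting quinone iminium to the 5-hydroxyindole, so that C3–C3a and N1–C7a are formed in one flask. The closest known reaction type is the Nenitzescu synthesis of 5-hydroxyindoles from benzoquinone and β-aminocrotonates, here stretched to an aldehyde-derived β-aryl enamine that has no acceptor group; C-alkylation of simple enamines by quinones is the other known half. The pyrrole ring closes 5-exo-trig, nitrogen onto the quinone carbonyl, and no stereocentre is formed. The step needs carbon rather than nitrogen attack on the quinone and nitrogen rather than oxygen ring closure: the β-carbon is the soft terminus that quinones normally take, and because the enamine is secondary only closure through nitrogen can lose a proton and end as a neutral aromatic indole, whereas the oxygen-closed N,O-aminal remains in equilibrium with open-chain 17 and is drained by oxidation to 18. Since benzoquinone is symmetric, the untouched carbonyl can only become the C5 hydroxyl para to N1; inverse addition keeps quinone in excess over enamine, and acetic acid is added only after C–C bond formation to speed the dehydration.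

Step 10
Reactants: 19 3-(5-hydroxy-3-{2,3,5,6-tetramethoxy-4-[6-(3-methylbut-2-en-1-yl)-1-tosyl-1H-indol-3-yl]phenyl}-1H-indol-1-yl)propanenitrile
Product: 20 3-{2,3,5,6-tetramethoxy-4-[6-(3-methylbut-2-en-1-yl)-1H-indol-3-yl]phenyl}-1H-indol-5-ol (target)
Conditions: KOtBu (8 equiv), degassed THF, 0 °C → rt, then 60 °C; aq NH4Cl under argon
Reagents that add atoms: none
Why: Base-induced β-elimination (E1cB retro-aza-Michael) should expel the ring A indolide from the 2-cyanoethyl group as acrylonitrile, and tert-butoxide then takes the sulfonyl group from N1 of indole B (nucleophilic N-desulfonylation of an N-sulfonylindole), while the polyanion formed in an ethereal solvent resists deprotonation at the prenyl CH2.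

Compound list
1 | 6-bromo-1H-indole | Brc1ccc2cc[nH]c2c1 | starting material
2 | 6-(3-methylbut-2-en-1-yl)-1H-indole | CC(C)=CCc1ccc2cc[nH]c2c1 | intermediate
3 | 3-iodo-6-(3-methylbut-2-en-1-yl)-1H-indole | CC(C)=CCc1ccc2c(I)c[nH]c2c1 | intermediate (not isolated)
4 | 3-iodo-6-(3-methylbut-2-en-1-yl)-1-tosyl-1H-indole | CC(C)=CCc1ccc2c(I)cn(S(=O)(=O)c3ccc(C)cc3)c2c1 | intermediate
5 | [6-(3-methylbut-2-en-1-yl)-1-tosyl-1H-indol-3-yl]magnesium chloride | CC(C)=CCc1ccc2c([Mg]Cl)cn(S(=O)(=O)c3ccc(C)cc3)c2c1 | intermediate (not isolated)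
6 | 6-(3-methylbut-2-en-1-yl)-3-(4,4,5,5-tetramethyl-1,3,2-dioxaborolan-2-yl)-1-tosyl-1H-indole | CC(C)=CCc1ccc2c(B3OC(C)(C)C(C)(C)O3)cn(S(=O)(=O)c3ccc(C)cc3)c2c1 | intermediate
7 | 1,2,4,5-tetramethoxybenzene | COc1cc(OC)c(OC)cc1OC | starting material
8 | 1,4-dibromo-2,3,5,6-tetramethoxybenzene | COc1c(OC)c(Br)c(OC)c(OC)c1Br | intermediate
9 | (4-bromo-2,3,5,6-tetramethoxyphenyl)lithium | COc1c(OC)c(Br)c(OC)c(OC)c1[Li] | intermediate (not isolated)
10 | 2-(4-bromo-2,3,5,6-tetramethoxyphenyl)ethan-1-ol | OCCc1c(OC)c(OC)c(Br)c(OC)c1OC | intermediate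
11 | 2-{2,3,5,6-tetramethoxy-4-[6-(3-methylbut-2-en-1-yl)-1-tosyl-1H-indol-3-yl]phenyl}ethan-1-ol | OCCc1c(OC)c(OC)c(-c2cn(S(=O)(=O)c3ccc(C)cc3)c3cc(CC=C(C)C)ccc23)c(OC)c1OC | intermediate
12 | 2-{2,3,5,6-tetramethoxy-4-[6-(3-methylbut-2-en-1-yl)-1-tosyl-1H-indol-3-yl]phenyl}acetaldehyde | O=CCc1c(OC)c(OC)c(-c2cn(S(=O)(=O)c3ccc(C)cc3)c3cc(CC=C(C)C)ccc23)c(OC)c1OC | intermediate
13 | 3-aminopropanenitrile | NCCC#N | starting material
14 | (E)-3-[(2-{2,3,5,6-tetramethoxy-4-[6-(3-methylbut-2-en-1-yl)-1-tosyl-1H-indol-3-yl]phenyl}ethylidene)amino]propanenitrile (aldimine tautomer) | N#CCC/N=C/Cc1c(OC)c(OC)c(-c2cn(S(=O)(=O)c3ccc(C)cc3)c3cc(CC=C(C)C)ccc23)c(OC)c1OC | intermediate (not isolated)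
15 | (E)-3-[(2-{2,3,5,6-tetramethoxy-4-[6-(3-methylbut-2-en-1-yl)-1-tosyl-1H-indol-3-yl]phenyl}ethenyl)amino]propanenitrile | N#CCCN/C=C/c1c(OC)c(OC)c(-c2cn(S(=O)(=O)c3ccc(C)cc3)c3cc(CC=C(C)C)ccc23)c(OC)c1OC | intermediate (key-step precursor)
16 | 1,4-benzoquinone | O=C1C=CC(=O)C=C1 | starting material
17 | 3-[(2-(2,5-dihydroxyphenyl)-2-{2,3,5,6-tetramethoxy-4-[6-(3-methylbut-2-en-1-yl)-1-tosyl-1H-indol-3-yl]phenyl}ethenyl)amino]propanenitrile, nitrogen cis to the dihydroxyphenyl ring | N#CCCN/C=C(/c1c(OC)c(OC)c(-c2cn(S(=O)(=O)c3ccc(C)cc3)c3cc(CC=C(C)C)ccc23)c(OC)c1OC)c1cc(O)ccc1O | intermediate (not isolated)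
18 | 3-[(2-(3,6-dioxocyclohexa-1,4-dien-1-yl)-2-{2,3,5,6-tetramethoxy-4-[6-(3-methylbut-2-en-1-yl)-1-tosyl-1H-indol-3-yl]phenyl}ethenyl)amino]propanenitrile, nitrogen cis to the quinone ring | N#CCCN/C=C(/c1c(OC)c(OC)c(-c2cn(S(=O)(=O)c3ccc(C)cc3)c3cc(CC=C(C)C)ccc23)c(OC)c1OC)C1=CC(=O)C=CC1=O | intermediate (not isolated)
19 | 3-(5-hydroxy-3-{2,3,5,6-tetramethoxy-4-[6-(3-methylbut-2-en-1-yl)-1-tosyl-1H-indol-3-yl]phenyl}-1H-indol-1-yl)propanenitrile | COc1c(OC)c(-c2cn(CCC#N)c3ccc(O)cc23)c(OC)c(OC)c1-c1cn(S(=O)(=O)c2ccc(C)cc2)c2cc(CC=C(C)C)ccc12 | intermediate (key-step product)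
20 | 3-{2,3,5,6-tetramethoxy-4-[6-(3-methylbut-2-en-1-yl)-1H-indol-3-yl]phenyl}-1H-indol-5-ol | COc1c(OC)c(-c2c[nH]c3ccc(O)cc23)c(OC)c(OC)c1-c1c[nH]c2cc(CC=C(C)C)ccc12 | target

Total step count: 10 steps.
Longest linear sequence: 8 steps (steps 1, 2, 3, 6, 7, 8, 9, 10 from 6-bromoindole); the ring C branch (steps 4, 5) joins at step 6.

Steps most likely to fail

1. Step 9. Ring closure may go through the phenolic oxygen onto the iminium carbon and then lose the amine (benzofuran formation). The enamine nitrogen may attack the quinone instead of the hindered β-carbon. The electron-rich product may be oxidised further by the excess quinone. Fallback with known chemistry: setting out from aldehyde 12, a palladium-catalysed annulation with 4-amino-3-iodophenol (Pd(OAc)2, DABCO, DMF, 85 °C; enamine formation, then intramolecular Heck-type arylation) should give 3-{2,3,5,6-tetramethoxy-4-[6-(3-methylbut-2-en-1-yl)-1-tosyl-1H-indol-3-yl]phenyl}-1H-indol-5-ol F1, in which ring A carries no nitrogen substituent. Reductive N-desulfonylation (Mg, MeOH, rt) then comes back to the route at target 20.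

2. Step 10. The base may move the prenyl double bond into conjugation with indole B. The β-elimination from the electron-rich 5-oxidoindole may stay incomplete, with acrylonitrile adding back. The phenoxide may oxidise in air. Fallback: setting out from aldehyde 12, benzylamine replaces 13 in the condensation of step 8 and should give (E)-N-benzyl-2-{2,3,5,6-tetramethoxy-4-[6-(3-methylbut-2-en-1-yl)-1-tosyl-1H-indol-3-yl]phenyl}ethen-1-amine F2. Annulation with 16 under the conditions of step 9 should give 1-benzyl-3-{2,3,5,6-tetramethoxy-4-[6-(3-methylbut-2-en-1-yl)-1-tosyl-1H-indol-3-yl]phenyl}-1H-indol-5-ol F3. Sodium in liquid NH3/THF at −78 °C, added only to a persistent blue colour, cleaves N-benzyl and N-tosyl by electron transfer in place of elimination and comes back to the route at target 20.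

3. Step 6. The 3-indolylboronate may protodeboronate before transmetalation, coupling at the doubly ortho-substituted bromide may be slow, and hot aqueous base may remove part of the tosyl group. Fallback: setting out from iodide 4, magnesium reagent 5 (made as in step 3) is quenched with Bu3SnCl to give 6-(3-methylbut-2-en-1-yl)-1-tosyl-3-(tributylstannyl)-1H-indole F4. A base-free Stille coupling with bromide 10 (Pd(PPh3)4, CuI, CsF, DMF, 80 °C) comes back to the route at alcohol 11.

Further compounds
F1 | step 9 | 3-{2,3,5,6-tetramethoxy-4-[6-(3-methylbut-2-en-1-yl)-1-tosyl-1H-indol-3-yl]phenyl}-1H-indol-5-ol | COc1c(OC)c(-c2c[nH]c3ccc(O)cc23)c(OC)c(OC)c1-c1cn(S(=O)(=O)c2ccc(C)cc2)c2cc(CC=C(C)C)ccc12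
F2 | step 10 | (E)-N-benzyl-2-{2,3,5,6-tetramethoxy-4-[6-(3-methylbut-2-en-1-yl)-1-tosyl-1H-indol-3-yl]phenyl}ethen-1-amine | c1ccccc1CN/C=C/c1c(OC)c(OC)c(-c2cn(S(=O)(=O)c3ccc(C)cc3)c3cc(CC=C(C)C)ccc23)c(OC)c1OC
F3 | step 10 | 1-benzyl-3-{2,3,5,6-tetramethoxy-4-[6-(3-methylbut-2-en-1-yl)-1-tosyl-1H-indol-3-yl]phenyl}-1H-indol-5-ol | COc1c(OC)c(-c2cn(Cc3ccccc3)c3ccc(O)cc23)c(OC)c(OC)c1-c1cn(S(=O)(=O)c2ccc(C)cc2)c2cc(CC=C(C)C)ccc12
F4 | step 6 | 6-(3-methylbut-2-en-1-yl)-1-tosyl-3-(tributylstannyl)-1H-indole | CC(C)=CCc1ccc2c([Sn](CCCC)(CCCC)CCCC)cn(S(=O)(=O)c3ccc(C)cc3)c2c1
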